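**Retrosynthetic overview**
1. Numbering: benzene ring A carries C1 (CO2H), C2 (OH), C4 (OMe) and C6 (side chain), and the chain runs from C1' (benzylic CH2) through C2' (ketone) to C13' (CH2OH). The plan rests on three facts: C6 is the only C–H next to the C1 carboxyl because C2 holds the OH; the C6 substituent is an acylmethyl unit (C1'H2–C2'=O); and a carboxyl oxygen and C2' are spaced to close a six-membered ring.
2. Last disconnection: hydroxide releases the keto acid from its enol lactone, an 8-hydroxy-6-methoxy-3-alkylisocoumarin (pyranone ring B fused on C1–C6). The C13' silyl ether is removed one step earlier, on the robust lactone.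
3. Key disconnection: the C6–C1' bond and the O–C2' bond of ring B are made in one operation from 2-hydroxy-4-methoxybenzoic acid and a keto sulfoxonium ylide (an acylmethyl carbene equivalent) under [Cp*RhCl2]2/NaOAc.
4. The ylide comes from 12-hydroxydodecanoic acid (methyl ester, TBS ether) and dimethylsulfoxonium methylide, which supplies C1'.
5. Ring order: ring A is bought; ring B is the only ring made (step 4) and is opened again on purpose in step 6.

Key step: step 4

Remark: the target has no stereocentre and is taken as the open keto acid as drawn, which may equilibrate with its lactol tautomer in solution.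

**Route**

Step 1
Reactants: 1 12-hydroxydodecanoic acid
Product: 2 methyl 12-hydroxydodecanoate
Conditions: MeOH, H2SO4 (cat.), reflux
Reagents that add atoms: methanol, CO
Why: Fischer esterification in a large excess of methanol should drive the acid to its methyl ester, with the dilution suppressing oligoester formation through the free primary alcohol.

Step 2
Reactants: 2 methyl 12-hydroxydodecanoate
Product: 3 methyl 12-(tert-butyldimethylsilyloxy)dodecanoate
Conditions: TBSCl, imidazole, DMF, 0 °C → rt
Reagents that add atoms: tert-butyldimethylsilyl chloride, CC(C)(C)[Si](C)(C)Cl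
Why: Imidazole-promoted silylation of an unhindered primary alcohol is routine and leaves the methyl ester untouched.

Step 3
Reactants: 3 methyl 12-(tert-butyldimethylsilyloxy)dodecanoate; 4 trimethylsulfoxonium iodide
Product: 6 dimethylsulfoxonium 13-(tert-butyldimethylsilyloxy)-2-oxotridecylide, via dimethylsulfoxonium methylide 5 (not isolated)
Conditions: 4 (3 equiv), KOtBu (3 equiv), THF, reflux; then 3, THF, reflux
Reagents that add atoms: none
Why: In this acylation of the Corey–Chaykovsky reagent, methylide 5 adds to the ester carbonyl, methoxide leaves, and the acidic β-keto sulfoxonium salt is deprotonated at once to the stabilised ylide, which resists a second addition, while the silyl ether tolerates the base.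

Step 4
Reactants: 6 dimethylsulfoxonium 13-(tert-butyldimethylsilyloxy)-2-oxotridecylide; 7 2-hydroxy-4-methoxybenzoic acid
Product: 10 8-hydroxy-6-methoxy-3-[11-(tert-butyldimethylsilyloxy)undecyl]-1H-isochromen-1-one, via keto acid 8 (not isolated), via lactol 9 (not isolated)
Conditions: [Cp*RhCl2]2 (5 mol %), NaOAc (0.5 equiv), 6 (1.5 equiv, added in portions), (CF3)2CHOH, 80 °C, sealed tube, Ar
Reagents that add atoms: none
Why: Chloride/acetate exchange puts the carboxylate of 7 on trivalent rhodium, and acetate-assisted concerted metalation–deprotonation of C6–H gives a five-membered rhodacycle. Ylide 6 binds through its carbanionic carbon, expels DMSO to leave a rhodium carbene, the aryl group migrates onto that carbon to forge C6–C1', and protodemetalation releases keto acid 8 and returns the catalyst. The closest known reaction type is the Cp*Rh- or (p-cymene)Ru-catalysed C–H acylmethylation/annulation of benzoic acids with α-keto sulfoxonium ylides to 3-substituted isocoumarins, and free salicylic acids are known to take part in the related Cp*Rh carboxylate-directed annulations with alkynes. Ring B closes by 6-exo-trig addition of a carboxyl oxygen to the C2' ketone to give lactol 9, and loss of water across C1'–C2', favoured by conjugation with ring A and by the hydrogen-bond-donating solvent, gives the enol lactone; the lactol centre is racemic and vanishes, so no stereocentre has to be controlled. The step needs site selectivity, which the substrate fixes because C2 carries OH and C6–H is the only ortho C–H, a fact that also excludes double acylmethylation. It also needs C–H over O–H functionalisation, which is helped by the hydrogen bond that ties the C2 hydroxyl to the carboxyl, by the acetate buffer and by portionwise addition of 6, while the silver-free medium at 80 °C limits protodecarboxylation and any loss of the silyl ether only anticipates step 5.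

Step 5
Reactants: 10 8-hydroxy-6-methoxy-3-[11-(tert-butyldimethylsilyloxy)undecyl]-1H-isochromen-1-one
Product: 11 8-hydroxy-3-(11-hydroxyundecyl)-6-methoxy-1H-isochromen-1-one
Conditions: HF·pyridine, pyridine, THF, 0 °C → rt (plastic vessel)
Reagents that add atoms: none
Why: Fluoride-mediated desilylation is driven by the strong Si–F bond, the pyridine buffer spares the enol lactone and the phenol, and doing it at the stable isocoumarin stage saves the sensitive keto acid one operation.

Step 6
Reactants: 11 8-hydroxy-3-(11-hydroxyundecyl)-6-methoxy-1H-isochromen-1-one
Product: 13 2-hydroxy-6-(13-hydroxy-2-oxotridecyl)-4-methoxybenzoic acid (CNP0165592.0), via potassium keto carboxylate 12 (not isolated)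
Conditions: KOH (aq), THF, rt, Ar; then 1 M HCl, 0 °C, to pH 3, quick EtOAc extraction, evaporation below 25 °C
Reagents that add atoms: potassium hydroxide, [K+].[OH-]
Why: In this saponification of an enol lactone, hydroxide adds to the lactone carbonyl, the expelled C2' enolate tautomerises to the ketone so that opening to carboxylate 12 is irreversible in base, and protonation in the cold with fast extraction should deliver the free acid before acid-catalysed relactonisation sets in.

**Compound list**
1 | 12-hydroxydodecanoic acid | OCCCCCCCCCCCC(=O)O | starting material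
2 | methyl 12-hydroxydodecanoate | COC(=O)CCCCCCCCCCCO | intermediate
3 | methyl 12-(tert-butyldimethylsilyloxy)dodecanoate | COC(=O)CCCCCCCCCCCO[Si](C)(C)C(C)(C)C | intermediate
4 | trimethylsulfoxonium iodide | C[S+](C)(C)=O.[I-] | starting material
5 | dimethylsulfoxonium methylide (not isolated) | C=S(C)(C)=O | intermediate
6 | dimethylsulfoxonium 13-(tert-butyldimethylsilyloxy)-2-oxotridecylide | CS(C)(=O)=CC(=O)CCCCCCCCCCCO[Si](C)(C)C(C)(C)C | intermediate
7 | 2-hydroxy-4-methoxybenzoic acid | COc1ccc(C(=O)O)c(O)c1 | starting material
8 | 2-hydroxy-4-methoxy-6-[13-(tert-butyldimethylsilyloxy)-2-oxotridecyl]benzoic acid (not isolated) | COc1cc(O)c(C(=O)O)c(CC(=O)CCCCCCCCCCCO[Si](C)(C)C(C)(C)C)c1 | intermediate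
9 | 3,8-dihydroxy-6-methoxy-3-[11-(tert-butyldimethylsilyloxy)undecyl]isochroman-1-one (racemic lactol, not isolated) | COc1cc(O)c2c(c1)CC(O)(CCCCCCCCCCCO[Si](C)(C)C(C)(C)C)OC2=O | intermediate
10 | 8-hydroxy-6-methoxy-3-[11-(tert-butyldimethylsilyloxy)undecyl]-1H-isochromen-1-one | COc1cc(O)c2c(c1)C=C(CCCCCCCCCCCO[Si](C)(C)C(C)(C)C)OC2=O | intermediate
11 | 8-hydroxy-3-(11-hydroxyundecyl)-6-methoxy-1H-isochromen-1-one | COc1cc(O)c2c(c1)C=C(CCCCCCCCCCCO)OC2=O | intermediate
12 | potassium 2-hydroxy-6-(13-hydroxy-2-oxotridecyl)-4-methoxybenzoate (not isolated) | COc1cc(O)c(C(=O)[O-])c(CC(=O)CCCCCCCCCCCO)c1.[K+] | intermediate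
13 | 2-hydroxy-6-(13-hydroxy-2-oxotridecyl)-4-methoxybenzoic acid | COc1cc(O)c(C(=O)O)c(CC(=O)CCCCCCCCCCCO)c1 | target

**Step count and risks**
Total step count: 6. Longest linear sequence: 6 steps (1 → 2 → 3 → 6 → 10 → 11 → 13).

Steps most likely to fail:

1. Step 4.
   - Risk: rhodium may be tied up by O,O-chelation of the salicylate. The acid may protonate the ylide and then be O-alkylated by it. The electron-rich acid may also lose CO2 on heating, so that turnover stalls.
   - Fallback (polar benzylic acylation instead of C–H activation), setting out from 3 and coming back at 11. Ester 3 is converted with MeNH(OMe)·HCl and iPrMgCl (THF, −20 °C) into N-methoxy-N-methyl-12-(tert-butyldimethylsilyloxy)dodecanamide F1. Purchased methyl 2-hydroxy-4-methoxy-6-methylbenzoate F2 is capped with NaH and MOMCl (DMF, 0 °C) as methyl 4-methoxy-2-(methoxymethoxy)-6-methylbenzoate F3. Lateral lithiation of F3 with LiN(iPr)2 (THF, −78 °C) and acylation of the benzylic anion by F1 should give methyl 4-methoxy-2-(methoxymethoxy)-6-[13-(tert-butyldimethylsilyloxy)-2-oxotridecyl]benzoate F4. Warm aqueous HCl in THF then strips the acetal and the silyl ether and lets the enol oxygen close on the ester, which should deliver isocoumarin 11.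

2. Step 6.
   - Risk: the freed acid may close back to the lactone during acidification or concentration. The benzylic enolate may be oxidised by air in base. The salicylic acid may decarboxylate if the medium becomes too acidic.
   - Fallback (release of the acid under neutral conditions), setting out from 12 and coming back at 13. Excess KOH is neutralised with CO2, the solution is freeze-dried, and the salt is alkylated with benzyl bromide in DMF. This should give benzyl 2-hydroxy-6-(13-hydroxy-2-oxotridecyl)-4-methoxybenzoate F5, a neutral compound that can be chromatographed. Hydrogenolysis (H2, Pd/C, EtOAc, rt) should then free acid 13 without any contact with mineral acid, with filtration and cold evaporation as the only work-up.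

3. Step 3.
   - Risk: addition of the methylide to the unactivated, enolisable methyl ester may be slow. Enolisation, Claisen self-condensation and thermal decay of the methylide at reflux could then compete.
   - Fallback (a far better acyl donor, used cold), setting out from 3 and coming back at 6. LiOH (THF/H2O) followed by citric acid should give 12-(tert-butyldimethylsilyloxy)dodecanoic acid F6. EDC·HCl, 4-nitrophenol and catalytic DMAP (CH2Cl2) convert it into 4-nitrophenyl 12-(tert-butyldimethylsilyloxy)dodecanoate F7. This active ester should acylate methylide 5 at 0 °C to rt to give ylide 6.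

**Further compounds**
F1 | step 4 | N-methoxy-N-methyl-12-(tert-butyldimethylsilyloxy)dodecanamide | CON(C)C(=O)CCCCCCCCCCCO[Si](C)(C)C(C)(C)C
F2 | step 4 | methyl 2-hydroxy-4-methoxy-6-methylbenzoate (purchased) | COc1cc(C)c(C(=O)OC)c(O)c1
F3 | step 4 | methyl 4-methoxy-2-(methoxymethoxy)-6-methylbenzoate | COCOc1cc(OC)cc(C)c1C(=O)OC
F4 | step 4 | methyl 4-methoxy-2-(methoxymethoxy)-6-[13-(tert-butyldimethylsilyloxy)-2-oxotridecyl]benzoate | COCOc1cc(OC)cc(CC(=O)CCCCCCCCCCCO[Si](C)(C)C(C)(C)C)c1C(=O)OC
F5 | step 6 | benzyl 2-hydroxy-6-(13-hydroxy-2-oxotridecyl)-4-methoxybenzoate | COc1cc(O)c(C(=O)OCc2ccccc2)c(CC(=O)CCCCCCCCCCCO)c1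
F6 | step 3 | 12-(tert-butyldimethylsilyloxy)dodecanoic acid | OC(=O)CCCCCCCCCCCO[Si](C)(C)C(C)(C)C
F7 | step 3 | 4-nitrophenyl 12-(tert-butyldimethylsilyloxy)dodecanoate | O=C(CCCCCCCCCCCO[Si](C)(C)C(C)(C)C)Oc1ccc(cc1)[N+](=O)[O-]
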